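**Plan**

- Retrosynthesis: the two phenols are released last from benzyl ethers, the aryl ketone is traced back to a 1-arylvinyl group (C=CH2 for C=O) and the CH2OH group to a formyl group; the ring is then cut at O1–C2 and at C3–C4.
- Feature used: with the ring numbered O1, C2 (aryl), C3 (CH2OH), C4 (aroyl), C5, the atoms O1–C2–C3–CH=O form a β-alkoxy aldehyde (an alcohol added to a cinnamaldehyde), and O1–C5–C4–C(Ar)=CH2 is an allyl alkoxide, the ionised form of a 4-(1-arylvinyl)-1,3-dioxolan-2-one.
- Forward: O-benzylsinapaldehyde 2 (one step) and carbonate 11 (six steps) are joined, and the only ring of the target, the tetrahydrofuran, closes in that same step; oxidative cleavage of the alkene and hydrogenolysis finish the route.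
- Stereochemistry: C2 comes from the chiral secondary amine (face of the iminium ion), C3 from the (E)-enamine (trans to the C2 aryl), C4 from the chiral ligand on palladium acting on an equilibrating π-allyl complex, so racemic 11 suffices.
- All steps after the ring closure are run near neutral pH, because C4 becomes α to the ketone and β to the ring oxygen.

Key step: step 8

Assumption: which enantiomer of the phosphoramidite gives the 3,4-cis ring cannot be derived from a model with confidence; the route is written with the (Sa,R,R) ligand, and its mirror image is used instead if the first run shows 3,4-trans closure.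
Remark: ester 5 is used as the racemate, since its stereocentre is erased when 11 is ionised in step 8.

**Route**

Step 1
Reactants: 1 sinapaldehyde, (E)-3-(4-hydroxy-3,5-dimethoxyphenyl)acrylaldehyde
Product: 2 (E)-3-[4-(benzyloxy)-3,5-dimethoxyphenyl]acrylaldehyde (fragment 1)
Conditions: BnBr, K2CO3, DMF, rt
Reagents that add atoms: benzyl bromide, BrCc1ccccc1
Why: Williamson ether synthesis, in which the phenoxide of this vinylogous acid is alkylated on oxygen by the benzylic bromide while the (E)-enal is inert to K2CO3 at room temperature.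

Step 2
Reactants: 3 4-bromo-2,6-dimethoxyphenol
Product: 4 2-(benzyloxy)-5-bromo-1,3-dimethoxybenzene
Conditions: BnBr, K2CO3, DMF, 60 °C
Reagents that add atoms: benzyl bromide, BrCc1ccccc1
Why: Williamson ether synthesis on a 2,6-disubstituted phenol, for which warm DMF and a benzylic bromide are sufficient, with the aryl bromide untouched.

Step 3
Reactants: 5 methyl 2,2-dimethyl-1,3-dioxolane-4-carboxylate (racemic)
Product: 6 N-methoxy-N,2,2-trimethyl-1,3-dioxolane-4-carboxamide (racemic)
Conditions: MeNH(OMe)·HCl, i-PrMgCl, THF, −20 to 0 °C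
Reagents that add atoms: N,O-dimethylhydroxylamine hydrochloride, CNOC.Cl
Why: Ester aminolysis by the chloromagnesium amide formed in the flask, the standard entry to the N-methoxy-N-methylamide needed for a Weinreb ketone synthesis, under basic conditions that the acetonide tolerates.

Step 4
Reactants: 4 2-(benzyloxy)-5-bromo-1,3-dimethoxybenzene; 6 N-methoxy-N,2,2-trimethyl-1,3-dioxolane-4-carboxamide
Product: 8 [4-(benzyloxy)-3,5-dimethoxyphenyl](2,2-dimethyl-1,3-dioxolan-4-yl)methanone (racemic), via aryllithium 7 (not isolated)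
Conditions: n-BuLi, THF, −78 °C; then 6, −78 to 0 °C; aq. NH4Cl
Reagents that add atoms: none
Why: Bromine–lithium exchange at −78 °C outruns attack on the benzyl ether, and the Weinreb ketone synthesis stops at the ketone because the chelated tetrahedral adduct survives until the quench.

Step 5
Reactants: 8 [4-(benzyloxy)-3,5-dimethoxyphenyl](2,2-dimethyl-1,3-dioxolan-4-yl)methanone
Product: 9 4-{1-[4-(benzyloxy)-3,5-dimethoxyphenyl]vinyl}-2,2-dimethyl-1,3-dioxolane (racemic)
Conditions: Ph3PCH3Br, KOt-Bu, THF, 0 °C to rt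
Reagents that add atoms: methyltriphenylphosphonium bromide, C[P+](c1ccccc1)(c1ccccc1)c1ccccc1.[Br-]
Why: Wittig methylenation with the non-stabilised ylide is routine for α-alkoxy aryl ketones and leaves the acetonide and the benzyl ether alone; no stereocentre is formed.

Step 6
Reactants: 9 4-{1-[4-(benzyloxy)-3,5-dimethoxyphenyl]vinyl}-2,2-dimethyl-1,3-dioxolane
Product: 10 3-[4-(benzyloxy)-3,5-dimethoxyphenyl]but-3-ene-1,2-diol (racemic)
Conditions: AcOH/H2O (4:1), 40 °C
Reagents that add atoms: none
Why: Acid-catalysed acetal hydrolysis in aqueous acetic acid, which is too weak to protonate the 1,1-disubstituted styrene or to ionise the non-benzylic allylic alcohol.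

Step 7
Reactants: 10 3-[4-(benzyloxy)-3,5-dimethoxyphenyl]but-3-ene-1,2-diol
Product: 11 4-{1-[4-(benzyloxy)-3,5-dimethoxyphenyl]vinyl}-1,3-dioxolan-2-one (racemic, fragment 2)
Conditions: CDI, CH2Cl2, rt
Reagents that add atoms: 1,1'-carbonyldiimidazole, O=C(n1ccnc1)n1ccnc1
Why: Carbonylation of a 1,2-diol with CDI gives the five-membered cyclic carbonate by two acyl transfers under neutral conditions that spare the styrene.

Step 8
Reactants: 2 (E)-3-[4-(benzyloxy)-3,5-dimethoxyphenyl]acrylaldehyde; 11 4-{1-[4-(benzyloxy)-3,5-dimethoxyphenyl]vinyl}-1,3-dioxolan-2-one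
Product: 13 [(2S,3R,4S)-2-[4-(benzyloxy)-3,5-dimethoxyphenyl]-4-{1-[4-(benzyloxy)-3,5-dimethoxyphenyl]vinyl}tetrahydrofuran-3-yl]methanol, via aldehyde 12 (not isolated)
Conditions: Pd2(dba)3·CHCl3 (2.5 mol %), (Sa,R,R)-O,O'-(1,1'-binaphthalene-2,2'-diyl) N,N-bis(1-phenylethyl)phosphoramidite (10 mol %), (S)-2-[diphenyl(tert-butyldimethylsilyloxy)methyl]pyrrolidine (20 mol %), PhCO2H (10 mol %), THF, 0 °C to rt; then MeOH, NaBH4, 0 °C
Reagents that add atoms: none
Why: Proposed new method: zerovalent palladium ionises the allylic C–O bond of 11 and CO2 leaves, giving a 2-aryl-π-allylpalladium cation tethered to a primary alkoxide, while the (S)-amine turns 2 into its iminium ion; the alkoxide adds to the β-carbon (O1–C2), the resulting (E)-enamine attacks the substituted allyl terminus anti to palladium (C3–C4), hydrolysis releases aldehyde 12 and both catalysts, and NaBH4 in the same flask reduces the formyl group to give 13. The closest known reaction types are the palladium-catalysed decarboxylative (3+2) annulation of vinylethylene carbonates with doubly activated alkenes, the amine/palladium (3+2) annulation of vinylcyclopropanes with enals and the amine/palladium α-allylation of aldehydes; an oxygen-centred zwitterion has not been paired with an iminium ion in this way. The tetrahydrofuran closes by a 5-exo attack of the enamine carbon on the allyl terminus that carries the CH2O tether, so the 1-arylvinyl group ends up outside the ring. C2 is set by the amine, whose diphenyl(silyloxy)methyl group screens the Re face of the β-carbon so that oxygen enters on the Si face and gives the (S) centre; C3 is set by the (E)-enamine reacting on the same open face, which puts the formyl group trans to the C2 aryl; C4 is set by the phosphoramidite on palladium. The step needs closure at the substituted allyl terminus and a 3,4-cis relation: the three-atom O–CH2–CH tether secures the first (five- against seven-membered ring), and the unsubstituted CH2 terminus lets the two diastereomeric π-allyl complexes from racemic 11 interconvert faster than the ring closes, which leaves the second to the ligand. The α-formyl centre can epimerise, so it is reduced before isolation, and the tert-butyldimethylsilyl ether on the amine is chosen so that the transient alkoxide does not strip silicon from the catalyst.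

Step 9
Reactants: 13 [(2S,3R,4S)-2-[4-(benzyloxy)-3,5-dimethoxyphenyl]-4-{1-[4-(benzyloxy)-3,5-dimethoxyphenyl]vinyl}tetrahydrofuran-3-yl]methanol
Product: 15 [4-(benzyloxy)-3,5-dimethoxyphenyl][(3R,4R,5S)-5-[4-(benzyloxy)-3,5-dimethoxyphenyl]-4-(hydroxymethyl)tetrahydrofuran-3-yl]methanone, via triol 14 (not isolated)
Conditions: OsO4 (2 mol %), NaIO4, 2,6-lutidine, dioxane/H2O (3:1), rt
Reagents that add atoms: osmium tetroxide, O=[Os](=O)(=O)=O (direct oxygen donor); sodium periodate, [Na+].[O-]I(=O)(=O)=O (restores the osmium oxide)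
Why: Lemieux–Johnson oxidation, in which OsO4 dihydroxylates the only alkene to triol 14 and NaIO4 cleaves its 1,2-diol to the aryl ketone and formaldehyde, while 2,6-lutidine keeps the medium near neutral so that C4 should neither epimerise nor undergo β-elimination of the ring oxygen; no stereocentre is formed.

Step 10
Reactants: 15 [4-(benzyloxy)-3,5-dimethoxyphenyl][(3R,4R,5S)-5-[4-(benzyloxy)-3,5-dimethoxyphenyl]-4-(hydroxymethyl)tetrahydrofuran-3-yl]methanone
Product: 16 ciwujiatone, (4-hydroxy-3,5-dimethoxyphenyl)[(3R,4R,5S)-5-(4-hydroxy-3,5-dimethoxyphenyl)-4-(hydroxymethyl)tetrahydrofuran-3-yl]methanone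
Conditions: H2 (1 atm), 10% Pd/C, EtOAc, rt
Reagents that add atoms: none
Why: Hydrogenolysis of the two aryl benzyl ethers over Pd/C should be much faster at 1 atm in ethyl acetate than reduction of the electron-rich aryl ketone or cleavage of the benzylic ring C–O bond, and it is neutral, so the three stereocentres stay as set.

**Compound list**

1 | sinapaldehyde, (E)-3-(4-hydroxy-3,5-dimethoxyphenyl)acrylaldehyde | COc1cc(/C=C/C=O)cc(OC)c1O | starting material
2 | (E)-3-[4-(benzyloxy)-3,5-dimethoxyphenyl]acrylaldehyde (fragment 1) | O=C/C=C/c1cc(OC)c(OCc2ccccc2)c(OC)c1 | intermediate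
3 | 4-bromo-2,6-dimethoxyphenol | COc1cc(Br)cc(OC)c1O | starting material
4 | 2-(benzyloxy)-5-bromo-1,3-dimethoxybenzene | COc1cc(Br)cc(OC)c1OCc1ccccc1 | intermediate
5 | methyl 2,2-dimethyl-1,3-dioxolane-4-carboxylate (racemic) | COC(=O)C1COC(C)(C)O1 | starting material
6 | N-methoxy-N,2,2-trimethyl-1,3-dioxolane-4-carboxamide (racemic) | CON(C)C(=O)C1COC(C)(C)O1 | intermediate
7 | [4-(benzyloxy)-3,5-dimethoxyphenyl]lithium | [Li]c1cc(OC)c(OCc2ccccc2)c(OC)c1 | intermediate (not isolated)
8 | [4-(benzyloxy)-3,5-dimethoxyphenyl](2,2-dimethyl-1,3-dioxolan-4-yl)methanone (racemic) | COc1cc(C(=O)C2COC(C)(C)O2)cc(OC)c1OCc1ccccc1 | intermediate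
9 | 4-{1-[4-(benzyloxy)-3,5-dimethoxyphenyl]vinyl}-2,2-dimethyl-1,3-dioxolane (racemic) | C=C(c1cc(OC)c(OCc2ccccc2)c(OC)c1)C1COC(C)(C)O1 | intermediate
10 | 3-[4-(benzyloxy)-3,5-dimethoxyphenyl]but-3-ene-1,2-diol (racemic) | C=C(c1cc(OC)c(OCc2ccccc2)c(OC)c1)C(O)CO | intermediate
11 | 4-{1-[4-(benzyloxy)-3,5-dimethoxyphenyl]vinyl}-1,3-dioxolan-2-one (racemic, fragment 2) | C=C(c1cc(OC)c(OCc2ccccc2)c(OC)c1)C1COC(=O)O1 | intermediate
12 | (2S,3S,4S)-2-[4-(benzyloxy)-3,5-dimethoxyphenyl]-4-{1-[4-(benzyloxy)-3,5-dimethoxyphenyl]vinyl}tetrahydrofuran-3-carbaldehyde (2,3-trans, 3,4-cis) | C=C(c1cc(OC)c(OCc2ccccc2)c(OC)c1)[C@H]1CO[C@H](c2cc(OC)c(OCc3ccccc3)c(OC)c2)[C@H]1C=O | intermediate (not isolated)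
13 | [(2S,3R,4S)-2-[4-(benzyloxy)-3,5-dimethoxyphenyl]-4-{1-[4-(benzyloxy)-3,5-dimethoxyphenyl]vinyl}tetrahydrofuran-3-yl]methanol | C=C(c1cc(OC)c(OCc2ccccc2)c(OC)c1)[C@H]1CO[C@H](c2cc(OC)c(OCc3ccccc3)c(OC)c2)[C@H]1CO | intermediate
14 | 1-[4-(benzyloxy)-3,5-dimethoxyphenyl]-1-[(3R,4R,5S)-5-[4-(benzyloxy)-3,5-dimethoxyphenyl]-4-(hydroxymethyl)tetrahydrofuran-3-yl]ethane-1,2-diol (tertiary carbinol centre unassigned) | OCC(O)(c1cc(OC)c(OCc2ccccc2)c(OC)c1)[C@H]1CO[C@H](c2cc(OC)c(OCc3ccccc3)c(OC)c2)[C@H]1CO | intermediate (not isolated)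
15 | [4-(benzyloxy)-3,5-dimethoxyphenyl][(3R,4R,5S)-5-[4-(benzyloxy)-3,5-dimethoxyphenyl]-4-(hydroxymethyl)tetrahydrofuran-3-yl]methanone | COc1cc(C(=O)[C@H]2CO[C@H](c3cc(OC)c(OCc4ccccc4)c(OC)c3)[C@H]2CO)cc(OC)c1OCc1ccccc1 | intermediate
16 | ciwujiatone, (4-hydroxy-3,5-dimethoxyphenyl)[(3R,4R,5S)-5-(4-hydroxy-3,5-dimethoxyphenyl)-4-(hydroxymethyl)tetrahydrofuran-3-yl]methanone | COc1cc(C(=O)[C@H]2CO[C@H](c3cc(OC)c(O)c(OC)c3)[C@H]2CO)cc(OC)c1O | target

**Step count and risks**

Total step count: 10. Longest linear sequence: 8 steps (steps 2, 4, 5, 6, 7, 8, 9, 10 from phenol 3; equally steps 3 to 10 from ester 5).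

Steps most likely to fail:

1. Step 8 (proposed new method).
   - What may go wrong: the alkoxide may add to the iminium ion too slowly, so that allylation of the dienamine of 2, oligomerisation of the zwitterion or N-allylation of the amine take over. The ligand may not override the substrate preference at C4, giving 3,4-trans closure. The α-formyl centre may epimerise before it is reduced.
   - Fallback (known chemistry, a menthol-derived butenolide as chiral auxiliary and the lactone aldol sequence of classical lignan synthesis): it sets out from aryl bromide 4 and returns at ketone 15, so that steps 8 and 9 are bypassed. Aryllithium 7 from 4 is formylated with DMF to 4-(benzyloxy)-3,5-dimethoxybenzaldehyde F1 (also purchasable), and F1 with propane-1,3-dithiol and BF3·OEt2 gives 2-[4-(benzyloxy)-3,5-dimethoxyphenyl]-1,3-dithiane F2. Lithiated F2 (n-BuLi, THF, −78 °C) should add to (5R)-5-(l-menthyloxy)furan-2(5H)-one (CC(C)[C@@H]1CC[C@@H](C)C[C@H]1O[C@@H]1OC(=O)C=C1) anti to the menthyloxy group, and the lactone enolate is trapped with F1 anti to the new substituent, giving the trans-3,4-disubstituted 5-(menthyloxy)lactone F3. LiAlH4 reduces the lactone and the acetal carbon, with loss of menthol, to the triol F4. Camphorsulfonic acid in CH2Cl2 then closes the ring through the benzylic cation to the tetrahydrofuran dithiane F5. The aryl should settle trans to the neighbouring CH2OH group, and the trans lactone translates into the 3,4-cis ring. MeI and CaCO3 in aqueous MeCN remove the dithiane and give 15.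

2. Step 10.
   - What may go wrong: over-reduction, that is hydrogenolysis of the benzylic C2–O1 bond of the ring or reduction of the aryl ketone once the benzyl ethers are gone.
   - Fallback: from 15 straight to 16 by Lewis-acid debenzylation, BCl3 with pentamethylbenzene as trap for the benzyl cation, CH2Cl2, −78 °C, then methanol. It is non-reductive, so neither the ring C–O bond nor the ketone is exposed to hydrogen, and the low temperature should spare the aryl methyl ethers. No new compound is made.

3. Step 9.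
   - What may go wrong: slow osmylation of the hindered, electron-rich 1,1-disubstituted alkene, oxidation of the electron-rich rings by periodate during a long reaction, or epimerisation at C4 once the ketone is present in the aqueous buffered medium.
   - Fallback: from 13 to 15 with the alcohol masked and ozone as the oxidant. TESCl and imidazole give the triethylsilyl ether F6, ozonolysis (O3, pyridine, CH2Cl2, −78 °C; then Me2S) gives the silylated ketone F7, and AcOH/THF/H2O releases 15.

Further compounds
F1 | step 8 | 4-(benzyloxy)-3,5-dimethoxybenzaldehyde | COc1cc(C=O)cc(OC)c1OCc1ccccc1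
F2 | step 8 | 2-[4-(benzyloxy)-3,5-dimethoxyphenyl]-1,3-dithiane | COc1cc(C2SCCCS2)cc(OC)c1OCc1ccccc1
F3 | step 8 | (3S,4R,5R)-4-{2-[4-(benzyloxy)-3,5-dimethoxyphenyl]-1,3-dithian-2-yl}-3-{[4-(benzyloxy)-3,5-dimethoxyphenyl](hydroxy)methyl}-5-[(1R,2S,5R)-menthyloxy]dihydrofuran-2(3H)-one (carbinol centre mixed) | CC(C)[C@@H]1CC[C@@H](C)C[C@H]1O[C@@H]1OC(=O)[C@H](C(O)c2cc(OC)c(OCc3ccccc3)c(OC)c2)[C@H]1C1(c2cc(OC)c(OCc3ccccc3)c(OC)c2)SCCCS1
F4 | step 8 | (2R,3R)-2-{2-[4-(benzyloxy)-3,5-dimethoxyphenyl]-1,3-dithian-2-yl}-3-{[4-(benzyloxy)-3,5-dimethoxyphenyl](hydroxy)methyl}butane-1,4-diol (carbinol centre mixed) | OC[C@H](C(O)c1cc(OC)c(OCc2ccccc2)c(OC)c1)[C@H](CO)C1(c2cc(OC)c(OCc3ccccc3)c(OC)c2)SCCCS1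
F5 | step 8 | [(2S,3R,4R)-2-[4-(benzyloxy)-3,5-dimethoxyphenyl]-4-{2-[4-(benzyloxy)-3,5-dimethoxyphenyl]-1,3-dithian-2-yl}tetrahydrofuran-3-yl]methanol | COc1cc(C2(SCCCS2)[C@H]2CO[C@H](c3cc(OC)c(OCc4ccccc4)c(OC)c3)[C@H]2CO)cc(OC)c1OCc1ccccc1
F6 | step 9 | {[(2S,3R,4S)-2-[4-(benzyloxy)-3,5-dimethoxyphenyl]-4-{1-[4-(benzyloxy)-3,5-dimethoxyphenyl]vinyl}tetrahydrofuran-3-yl]methoxy}triethylsilane | C=C(c1cc(OC)c(OCc2ccccc2)c(OC)c1)[C@H]1CO[C@H](c2cc(OC)c(OCc3ccccc3)c(OC)c2)[C@H]1CO[Si](CC)(CC)CC
F7 | step 9 | [4-(benzyloxy)-3,5-dimethoxyphenyl][(3R,4R,5S)-5-[4-(benzyloxy)-3,5-dimethoxyphenyl]-4-{[(triethylsilyl)oxy]methyl}tetrahydrofuran-3-yl]methanone | COc1cc(C(=O)[C@H]2CO[C@H](c3cc(OC)c(OCc4ccccc4)c(OC)c3)[C@H]2CO[Si](CC)(CC)CC)cc(OC)c1OCc1ccccc1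
F0 | step 10 | none | none
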